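**Retrosynthetic overview**

1. Target 18 comes from (2R)-flavanone 17 by hydrogenolysis of four benzyl ethers.
2. Ring C (O1–C2–C3–C4–C4a–C8a) is not closed as a six-membered ring. It arises in step 10 by one-carbon ring expansion of the five-membered ring (O1, C2, C4, C4a, C8a) of ring-fused cyclopropanol 14: β-scission of the C2–C4 bond, then chiral-nickel arylation of the C2 radical with PhBr (sets C2–Ph and 2R).
3. Enabling feature: ketone C4 and ether carbon C2 sit 1,3 across the single methylene C3 (a β-aryloxy ketone, the retron of a cyclopropanol). O1 stabilises the C2 radical, and the electron-rich ring A aryl on C4 eases oxidation.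
4. 14 comes from CH2 transfer to 3-silyloxybenzofuran 12, from benzofuranone 11, from Friedel–Crafts closure of aryloxyacetic acid 9. Phenol 8 is symmetric (free OH para to the benzyl group), so the 6- versus 8-benzyl question cannot arise.
5. 8 comes from aryllithium 5 plus aldehyde 2, deoxygenation, and Br→OH. Ring order: both arenes are bought; furanone ring (step 7), cyclopropane (step 9), ring C by expansion (step 10).

Key step: step 10

Remark: the stereodescriptor of the given SMILES is read as (2R) (O1 > phenyl > C3 > H); atom numbers in the text are flavanone numbers unless a compound name says otherwise.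

**Step 1**
Reactants: 1 4-bromo-2,6-difluorobenzaldehyde
Product: 2 4-bromo-2,6-bis(benzyloxy)benzaldehyde
Conditions: BnOH (2.2 equiv), NaH (2.2 equiv), DMF, 0 to 50 °C
Reagents that add atoms: benzyl alcohol OCc1ccccc1
Why: Twofold nucleophilic aromatic substitution (SNAr) in which benzyl oxide displaces the two fluorides ortho to the activating formyl group much faster than the para bromide, giving a symmetric ring A precursor in which the bromine is a masked O1.

**Step 2**
Reactants: 3 3-bromobenzene-1,2-diol
Product: 4 1,2-bis(benzyloxy)-3-bromobenzene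
Conditions: BnBr (2.2 equiv), K2CO3, DMF, 60 °C
Reagents that add atoms: benzyl bromide BrCc1ccccc1
Why: Williamson ether synthesis on both catechol hydroxyls under standard carbonate conditions.

**Step 3**
Reactants: 4 1,2-bis(benzyloxy)-3-bromobenzene; 2 4-bromo-2,6-bis(benzyloxy)benzaldehyde
Product: 6 [4-bromo-2,6-bis(benzyloxy)phenyl][2,3-bis(benzyloxy)phenyl]methanol (racemic), via aryllithium 5 (not isolated)
Conditions: n-BuLi (1.0 equiv), THF, −78 °C; then 2, −78 to −40 °C; H2O
Reagents that add atoms: none
Why: Bromine–lithium exchange on 4 is fast at −78 °C and the aryllithium adds 1,2 to the non-enolisable aldehyde while the aryl bromide of 2 stays untouched at this temperature, giving the diarylmethanol as a racemate whose carbinol stereocentre is erased in step 4.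

**Step 4**
Reactants: 6 [4-bromo-2,6-bis(benzyloxy)phenyl][2,3-bis(benzyloxy)phenyl]methanol
Product: 7 1,3-bis(benzyloxy)-2-[2,3-bis(benzyloxy)benzyl]-5-bromobenzene
Conditions: Et3SiH, CF3CO2H, CH2Cl2, 0 °C
Reagents that add atoms: none
Why: Ionic hydrogenation, in which the doubly benzylic carbinol ionises in trifluoroacetic acid to a cation stabilised by the two ortho benzyloxy groups and is reduced by the silane, leaving aryl bromide and benzyl ethers intact.

**Step 5**
Reactants: 7 1,3-bis(benzyloxy)-2-[2,3-bis(benzyloxy)benzyl]-5-bromobenzene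
Product: 8 3,5-bis(benzyloxy)-4-[2,3-bis(benzyloxy)benzyl]phenol
Conditions: Pd2(dba)3 (2 mol%), tBuXPhos (8 mol%), KOH, 1,4-dioxane/H2O, 100 °C; then aq. HCl
Reagents that add atoms: potassium hydroxide [K+].[OH-]
Why: Palladium-catalysed hydroxylation of an unhindered aryl bromide (Buchwald–Hartwig-type C–O coupling with hydroxide) unmasks the one oxygen para to the benzyl group, so O1 is differentiated from O5 and O7 by construction.

**Step 6**
Reactants: 8 3,5-bis(benzyloxy)-4-[2,3-bis(benzyloxy)benzyl]phenol
Product: 9 {3,5-bis(benzyloxy)-4-[2,3-bis(benzyloxy)benzyl]phenoxy}acetic acid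
Conditions: NaH (2.5 equiv), BrCH2CO2H, THF/DMF, 0 to 60 °C; then aq. HCl
Reagents that add atoms: bromoacetic acid OC(=O)CBr
Why: Williamson O-alkylation of the sodium phenoxide with sodium bromoacetate places the future C2 and C4 carbons on the only free hydroxyl.

**Step 7**
Reactants: 9 {3,5-bis(benzyloxy)-4-[2,3-bis(benzyloxy)benzyl]phenoxy}acetic acid
Product: 11 4,6-bis(benzyloxy)-5-[2,3-bis(benzyloxy)benzyl]-1-benzofuran-3(2H)-one, via mixed anhydride 10 (not isolated)
Conditions: (CF3CO)2O (2 equiv), CH2Cl2, 0 to 25 °C; aq. NaHCO3 work-up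
Reagents that add atoms: none
Why: Intramolecular Friedel–Crafts acylation through the mixed trifluoroacetic anhydride closes the five-membered furanone ring (5-exo attack of the very electron-rich arene, forming C4–C4a), and because the two positions ortho to O1 are equivalent only the regioisomer that maps onto the 6-benzyl flavanone can form.

**Step 8**
Reactants: 11 4,6-bis(benzyloxy)-5-[2,3-bis(benzyloxy)benzyl]-1-benzofuran-3(2H)-one
Product: 12 {4,6-bis(benzyloxy)-5-[2,3-bis(benzyloxy)benzyl]-1-benzofuran-3-yl}oxy(trimethyl)silane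
Conditions: Me3SiOTf, Et3N, CH2Cl2, 0 °C; non-aqueous work-up, used crude
Reagents that add atoms: trimethylsilyl trifluoromethanesulfonate C[Si](C)(C)OS(=O)(=O)C(F)(F)F
Why: Soft enolisation with a silyl triflate and amine base gives the aromatic 3-silyloxybenzofuran, which fixes an electron-rich enol ether double bond between C2 and C4 for methylene transfer.

**Step 9**
Reactants: 12 {4,6-bis(benzyloxy)-5-[2,3-bis(benzyloxy)benzyl]-1-benzofuran-3-yl}oxy(trimethyl)silane
Product: 14 4,6-bis(benzyloxy)-5-[2,3-bis(benzyloxy)benzyl]-1,1a-dihydro-6bH-cyclopropa[b][1]benzofuran-6b-ol (racemic), via silyloxycyclopropane 13 (not isolated)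
Conditions: Et2Zn, CH2I2, CH2Cl2, 0 to 25 °C; then K2CO3 (cat.), MeOH, 0 °C
Reagents that add atoms: diiodomethane ICI
Why: Furukawa-modified Simmons–Smith cyclopropanation of a silyl enol ether adds the methylene that becomes C3 across the C2=C4 bond, necessarily cis at the ring fusion (two new stereocentres, racemic, both erased or overwritten in step 10), and mild methanolysis frees the tertiary cyclopropanol.

**Step 10**
Reactants: 14 4,6-bis(benzyloxy)-5-[2,3-bis(benzyloxy)benzyl]-1,1a-dihydro-6bH-cyclopropa[b][1]benzofuran-6b-ol; 15 bromobenzene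
Product: 17 (2R)-5,7-bis(benzyloxy)-6-[2,3-bis(benzyloxy)benzyl]-2-phenyl-2,3-dihydro-4H-chromen-4-one, via C2 radical 16 (not isolated)
Conditions: [Ir(dF(CF3)ppy)2(dtbbpy)]PF6 (2 mol%), NiBr2·glyme (10 mol%), iPr-BiOX (12 mol%; the enantiomer that gives 2R, (S,S) tried first), 2,4,6-collidine (2 equiv), degassed MeCN/PhCF3, blue LEDs (450 nm), 25 °C
Reagents that add atoms: none
Why: Proposed new method: proton-coupled electron transfer from the cyclopropanol O–H of 14 to the photoexcited trivalent iridium complex (collidine as proton acceptor, eased by the electron-rich ring A aryl on C4) should give the C4 alkoxy radical, which undergoes β-scission of the internal C2–C4 bond so that the five-membered ring (O1, C2, C4, C4a, C8a) becomes the six-membered 4-chromanone ring with the radical on C2 (16); 16 is captured by the phenylnickel bromide formed from zerovalent nickel and 15, reductive elimination from trivalent nickel makes the C2–Ph bond, and the monovalent nickel left behind is reduced by the divalent iridium species to close both cycles. The closest known reaction types are the photoredox/nickel ring-opening arylation of tertiary cycloalkanols by alkoxy-radical β-scission, the FeCl3-mediated one-carbon ring expansion of ring-fused (silyloxy)cyclopropanes, and the nickel-catalysed enantioconvergent arylation of α-oxy and α-amino alkyl radicals; their combination on a ring-fused cyclopropanol with enantiocontrol has not been shown. No ring is closed by a new ring bond: ring C arises purely by one-atom ring expansion, C3 passing from the cyclopropane bridge into the ring when the zero-atom bridge C2–C4 of the 2-oxabicyclo[3.1.0]hexane unit breaks. The single stereocentre C2 is set in the nickel-centred C–C reductive elimination under control of the chiral bis(oxazoline) ligand, and since radical 16 is planar both enantiomers of racemic 14 converge on the same product. The step needs cleavage of the internal C2–C4 bond instead of the external C3–C4 bond and nickel capture of 16 faster than hydrogen-atom quench or β-hydride loss; the first is secured by the O1 lone pair, which stabilises the C2 radical, and by the fact that the alternative primary radical can return through 3-exo re-closure onto the ketone, the second by the nickel loading and by a weak non-nucleophilic base that also leaves the base-sensitive flavanone untouched.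

**Step 11**
Reactants: 17 (2R)-5,7-bis(benzyloxy)-6-[2,3-bis(benzyloxy)benzyl]-2-phenyl-2,3-dihydro-4H-chromen-4-one
Product: 18 (2R)-6-(2,3-dihydroxybenzyl)-5,7-dihydroxy-2-phenyl-2,3-dihydro-4H-chromen-4-one
Conditions: H2 (1 atm), 10% Pd/C, EtOAc/MeOH, 25 °C, stopped at complete debenzylation
Reagents that add atoms: none
Why: Palladium-catalysed hydrogenolysis removes the four benzyl ethers under neutral conditions that neither open nor epimerise the base-sensitive flavanone, so the C2 stereocentre set in step 10 is carried through unchanged.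

**Compound list**

1 | 4-bromo-2,6-difluorobenzaldehyde | O=Cc1c(F)cc(Br)cc1F | starting material
2 | 4-bromo-2,6-bis(benzyloxy)benzaldehyde | O=Cc1c(OCc2ccccc2)cc(Br)cc1OCc1ccccc1 | intermediate
3 | 3-bromobenzene-1,2-diol | Oc1cccc(Br)c1O | starting material
4 | 1,2-bis(benzyloxy)-3-bromobenzene | Brc1cccc(OCc2ccccc2)c1OCc1ccccc1 | intermediate
5 | [2,3-bis(benzyloxy)phenyl]lithium (formed in the flask) | [Li]c1cccc(OCc2ccccc2)c1OCc1ccccc1 | intermediate
6 | [4-bromo-2,6-bis(benzyloxy)phenyl][2,3-bis(benzyloxy)phenyl]methanol (racemic) | OC(c1c(OCc2ccccc2)cc(Br)cc1OCc1ccccc1)c1cccc(OCc2ccccc2)c1OCc1ccccc1 | intermediate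
7 | 1,3-bis(benzyloxy)-2-[2,3-bis(benzyloxy)benzyl]-5-bromobenzene | Brc1cc(OCc2ccccc2)c(Cc2cccc(OCc3ccccc3)c2OCc2ccccc2)c(OCc2ccccc2)c1 | intermediate
8 | 3,5-bis(benzyloxy)-4-[2,3-bis(benzyloxy)benzyl]phenol | Oc1cc(OCc2ccccc2)c(Cc2cccc(OCc3ccccc3)c2OCc2ccccc2)c(OCc2ccccc2)c1 | intermediate
9 | {3,5-bis(benzyloxy)-4-[2,3-bis(benzyloxy)benzyl]phenoxy}acetic acid | OC(=O)COc1cc(OCc2ccccc2)c(Cc2cccc(OCc3ccccc3)c2OCc2ccccc2)c(OCc2ccccc2)c1 | intermediate
10 | {3,5-bis(benzyloxy)-4-[2,3-bis(benzyloxy)benzyl]phenoxy}acetic trifluoroacetic anhydride (formed in the flask) | FC(F)(F)C(=O)OC(=O)COc1cc(OCc2ccccc2)c(Cc2cccc(OCc3ccccc3)c2OCc2ccccc2)c(OCc2ccccc2)c1 | intermediate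
11 | 4,6-bis(benzyloxy)-5-[2,3-bis(benzyloxy)benzyl]-1-benzofuran-3(2H)-one | O=C1COc2cc(OCc3ccccc3)c(Cc3cccc(OCc4ccccc4)c3OCc3ccccc3)c(OCc3ccccc3)c21 | intermediate
12 | {4,6-bis(benzyloxy)-5-[2,3-bis(benzyloxy)benzyl]-1-benzofuran-3-yl}oxy(trimethyl)silane | C[Si](C)(C)Oc1coc2cc(OCc3ccccc3)c(Cc3cccc(OCc4ccccc4)c3OCc3ccccc3)c(OCc3ccccc3)c12 | intermediate
13 | {4,6-bis(benzyloxy)-5-[2,3-bis(benzyloxy)benzyl]-1,1a-dihydro-6bH-cyclopropa[b][1]benzofuran-6b-yl}oxy(trimethyl)silane (racemic; cis fusion forced; formed in the flask) | C[Si](C)(C)OC12CC1Oc1cc(OCc3ccccc3)c(Cc3cccc(OCc4ccccc4)c3OCc3ccccc3)c(OCc3ccccc3)c12 | intermediate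
14 | 4,6-bis(benzyloxy)-5-[2,3-bis(benzyloxy)benzyl]-1,1a-dihydro-6bH-cyclopropa[b][1]benzofuran-6b-ol (racemic; cis fusion forced) | OC12CC1Oc1cc(OCc3ccccc3)c(Cc3cccc(OCc4ccccc4)c3OCc3ccccc3)c(OCc3ccccc3)c12 | intermediate
15 | bromobenzene | Brc1ccccc1 | starting material
16 | 5,7-bis(benzyloxy)-6-[2,3-bis(benzyloxy)benzyl]-4-oxo-3,4-dihydro-2H-chromen-2-yl radical (formed in the flask) | O=C1C[CH]Oc2cc(OCc3ccccc3)c(Cc3cccc(OCc4ccccc4)c3OCc3ccccc3)c(OCc3ccccc3)c21 | intermediate
17 | (2R)-5,7-bis(benzyloxy)-6-[2,3-bis(benzyloxy)benzyl]-2-phenyl-2,3-dihydro-4H-chromen-4-one | O=C1C[C@H](c2ccccc2)Oc2cc(OCc3ccccc3)c(Cc3cccc(OCc4ccccc4)c3OCc3ccccc3)c(OCc3ccccc3)c21 | intermediate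
18 | (2R)-6-(2,3-dihydroxybenzyl)-5,7-dihydroxy-2-phenyl-2,3-dihydro-4H-chromen-4-one | O=C1C[C@H](c2ccccc2)Oc2cc(O)c(Cc3cccc(O)c3O)c(O)c21 | target

**Step count and risks**

Total steps: 11. Longest linear sequence: 10 (steps 1 and 3 to 11); step 2 is a one-step side branch.

Steps most likely to fail:

- **Step 10 (Proposed new method).** What may go wrong:
  - two-electron nickel homoenolate opening of the external C3–C4 bond, which would transfer the aryl group to C3;
  - loss of a β-hydrogen from the C2–nickel intermediate, or hydrogen-atom quench of the C2 radical before capture;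
  - insufficient facial discrimination in the reductive elimination.

  Fallback with known chemistry, setting out from 14 and coming back at 17: oxidative one-carbon ring expansion of the cyclopropanol with FeCl3 (2.2 equiv) in DMF at 0 °C should give the 2-chlorochroman-4-one F1 by the same internal-bond β-scission followed by chlorine transfer. NaOAc in MeOH should then eliminate HCl to the chromone F2. Palladium-catalysed asymmetric conjugate addition of PhB(OH)2 to F2 (Pd(OCOCF3)2, (S)-t-BuPyOx, NH4PF6, H2O, ClCH2CH2Cl, 60 °C) would then set C2 and give 17. (S)-t-BuPyOx is expected by analogy with cyclic enones to favour 2R; the mirror-image ligand would be used otherwise.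

- **Step 9.** What may go wrong: slow methylene transfer to the hindered, arene-embedded enol ether, or Lewis-acid-triggered opening of the 1,2-dioxygenated cyclopropane by zinc iodide during reaction and work-up. Fallback, setting out from 11 and coming back at 14: deprotonation of 11 with LiN(SiMe3)2 in THF at −78 °C gives the lithium enolate F3. Treatment with CH2I2 and SmI2 (samarium carbenoid, oxygen-directed methylene transfer to a metal enolate) should give cyclopropanol 14 directly after aqueous work-up, without a silyl enol ether and without zinc.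

- **Step 7.** What may go wrong: acid-promoted loss or migration of the benzyl ether peri to the new carbonyl, or incomplete ring closure of the mixed anhydride. Fallback, setting out from 8 and coming back at 11, closing the ring with an aryl anion instead of an acyl cation:
  - bromination of 8 with N-bromosuccinimide (MeCN, −20 °C; only the two equivalent ortho positions are free) gives the bromophenol F4;
  - O-alkylation with 2-bromo-N-methoxy-N-methylacetamide (K2CO3, DMF) gives the Weinreb amide F5;
  - t-BuLi (2 equiv, THF, −100 °C) effects bromine–lithium exchange to the aryllithium F6, which closes onto the amide carbonyl (Parham cyclisation) and gives 11 on aqueous work-up.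

**Further compounds**

F1 | step 10 | 5,7-bis(benzyloxy)-6-[2,3-bis(benzyloxy)benzyl]-2-chloro-2,3-dihydro-4H-chromen-4-one (racemic) | O=C1CC(Cl)Oc2cc(OCc3ccccc3)c(Cc3cccc(OCc4ccccc4)c3OCc3ccccc3)c(OCc3ccccc3)c21
F2 | step 10 | 5,7-bis(benzyloxy)-6-[2,3-bis(benzyloxy)benzyl]-4H-chromen-4-one | O=c1ccoc2cc(OCc3ccccc3)c(Cc3cccc(OCc4ccccc4)c3OCc3ccccc3)c(OCc3ccccc3)c12
F3 | step 9 | lithium 4,6-bis(benzyloxy)-5-[2,3-bis(benzyloxy)benzyl]-1-benzofuran-3-olate | [Li+].[O-]c1coc2cc(OCc3ccccc3)c(Cc3cccc(OCc4ccccc4)c3OCc3ccccc3)c(OCc3ccccc3)c12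
F4 | step 7 | 3,5-bis(benzyloxy)-4-[2,3-bis(benzyloxy)benzyl]-2-bromophenol | Oc1cc(OCc2ccccc2)c(Cc2cccc(OCc3ccccc3)c2OCc2ccccc2)c(OCc2ccccc2)c1Br
F5 | step 7 | 2-{3,5-bis(benzyloxy)-4-[2,3-bis(benzyloxy)benzyl]-2-bromophenoxy}-N-methoxy-N-methylacetamide | CON(C)C(=O)COc1cc(OCc2ccccc2)c(Cc2cccc(OCc3ccccc3)c2OCc2ccccc2)c(OCc2ccccc2)c1Br
F6 | step 7 | (2,4-bis(benzyloxy)-3-[2,3-bis(benzyloxy)benzyl]-6-{2-[methoxy(methyl)amino]-2-oxoethoxy}phenyl)lithium | CON(C)C(=O)COc1cc(OCc2ccccc2)c(Cc2cccc(OCc3ccccc3)c2OCc2ccccc2)c(OCc2ccccc2)c1[Li]
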